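**Retrosynthetic overview**
- The target comes from its tri-O-benzyl ether by hydrogenolysis; rings B and D are bought and carried through.
- Rings A and C are formed last and together: intramolecular inverse-demand Diels–Alder / retro-Diels–Alder (loss of N2) of a 3-alkoxy-5-methoxypyridazine whose O–C2–C3–C4 tether ends in an internal alkyne carrying the arylethyl chain.
- The pyridazinyl ether comes from SNAr of the free benzylic (C2) alcohol on 3-chloro-5-methoxypyridazine, with the C3 oxygen held as a benzyl ether.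
- The alkynol comes from acetylide opening of a terminal erythro epoxide.
- Both stereocentres come from one Sharpless kinetic resolution of an aryl vinyl carbinol.

Assumption: the SMILES is read as (2R,3S), i.e. 2,3-trans (catechin-type); the benzyl-protected aldehyde, the benzyl-protected benzyl bromide and the chloropyridazine are taken as purchasable.

**Route**

Step 1
Reactants: 1 4-(benzyloxy)-3,5-dimethoxybenzaldehyde; 2 vinylmagnesium bromide
Product: 3 rac-1-[4-(benzyloxy)-3,5-dimethoxyphenyl]prop-2-en-1-ol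
Conditions: THF, 0 °C; then H2O
Reagents that add atoms: none
Why: Grignard 1,2-addition to the aldehyde gives the racemic allylic alcohol, which is resolved in the next step.

Step 2
Reactants: 3 rac-1-[4-(benzyloxy)-3,5-dimethoxyphenyl]prop-2-en-1-ol
Product: 4 (R)-[4-(benzyloxy)-3,5-dimethoxyphenyl][(2S)-oxiran-2-yl]methanol
Conditions: Ti(OiPr)4 (10 mol%), D-(−)-diisopropyl tartrate (15 mol%), t-BuOOH (0.55 equiv), 4 Å molecular sieves, CH2Cl2, −20 °C
Reagents that add atoms: tert-butyl hydroperoxide, CC(C)(C)OO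
Why: Sharpless kinetic resolution (Katsuki–Sharpless epoxidation of a secondary allylic alcohol): with the D-(−)-tartrate the (S)-alcohol is epoxidised fast and erythro-selectively, which sets both stereocentres (the future C2 and C3) at once, while (R)-3 stays behind and is separated (at most 50% yield).

Step 3
Reactants: 4 (R)-[4-(benzyloxy)-3,5-dimethoxyphenyl][(2S)-oxiran-2-yl]methanol
Product: 5 (2S)-2-{(R)-[4-(benzyloxy)-3,5-dimethoxyphenyl][(4-methoxybenzyl)oxy]methyl}oxirane
Conditions: NaH, PMBCl, THF–DMF (4:1), 0 °C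
Reagents that add atoms: 4-methoxybenzyl chloride, COc1ccc(CCl)cc1
Why: Williamson etherification at 0 °C traps the alkoxide before it can undergo Payne rearrangement and masks the benzylic oxygen so that only the hydroxyl created in step 5 is benzylated; no stereocentre is touched.

Step 4
Reactants: 6 3-(benzyloxy)benzyl bromide; 7 1-(trimethylsilyl)propyne
Product: 10 1-(benzyloxy)-3-(but-3-yn-1-yl)benzene, via lithiated silylpropyne 8 (not isolated), via silylated alkyne 9 (not isolated)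
Conditions: n-BuLi, THF, −78 to −20 °C; 6, −78 °C to rt; then MeOH, K2CO3 (cat.), rt
Reagents that add atoms: none
Why: Alkylation of the propargylic lithium reagent from 1-(trimethylsilyl)propyne by the benzylic bromide, followed by base-catalysed methanolysis of the C–Si bond, gives the terminal alkyne.

Step 5
Reactants: 5 (2S)-2-{(R)-[4-(benzyloxy)-3,5-dimethoxyphenyl][(4-methoxybenzyl)oxy]methyl}oxirane; 10 1-(benzyloxy)-3-(but-3-yn-1-yl)benzene
Product: 13 (1R,2S)-2-(benzyloxy)-1-[4-(benzyloxy)-3,5-dimethoxyphenyl]-7-[3-(benzyloxy)phenyl]hept-4-yn-1-yl 4-methoxybenzyl ether, via lithium acetylide 11 (not isolated), via lithium alkoxide 12 (not isolated)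
Conditions: n-BuLi, THF, −78 °C; 5, DMPU, −78 to 45 °C; then BnBr, rt
Reagents that add atoms: benzyl bromide, BrCc1ccccc1
Why: SN2 opening of the terminal epoxide at its CH2 carbon by the lithium acetylide leaves the C–O bond of the stereocentre intact (retention), and the resulting alkoxide is O-benzylated in the same flask (Williamson etherification).

Step 6
Reactants: 13 (1R,2S)-2-(benzyloxy)-1-[4-(benzyloxy)-3,5-dimethoxyphenyl]-7-[3-(benzyloxy)phenyl]hept-4-yn-1-yl 4-methoxybenzyl ether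
Product: 14 (1R,2S)-2-(benzyloxy)-1-[4-(benzyloxy)-3,5-dimethoxyphenyl]-7-[3-(benzyloxy)phenyl]hept-4-yn-1-ol
Conditions: DDQ, CH2Cl2–pH 7 buffer, 0 °C
Reagents that add atoms: none
Why: Oxidative PMB-ether cleavage (hydride abstraction by DDQ, then hydrolysis of the oxocarbenium ion) frees only the benzylic hydroxyl, with the benzyl ethers and the alkyne inert and no stereocentre touched.

Step 7
Reactants: 14 (1R,2S)-2-(benzyloxy)-1-[4-(benzyloxy)-3,5-dimethoxyphenyl]-7-[3-(benzyloxy)phenyl]hept-4-yn-1-ol; 15 3-chloro-5-methoxypyridazine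
Product: 16 3-{[(1R,2S)-2-(benzyloxy)-1-[4-(benzyloxy)-3,5-dimethoxyphenyl]-7-[3-(benzyloxy)phenyl]hept-4-yn-1-yl]oxy}-5-methoxypyridazine
Conditions: NaH, DMF, 0 to 70 °C
Reagents that add atoms: none
Why: Nucleophilic aromatic substitution (addition–elimination) of the sodium alkoxide at C3 of the chlorodiazine forms the aryl ether without breaking the carbinol C–O bond, so C1 keeps its configuration.

Step 8
Reactants: 16 3-{[(1R,2S)-2-(benzyloxy)-1-[4-(benzyloxy)-3,5-dimethoxyphenyl]-7-[3-(benzyloxy)phenyl]hept-4-yn-1-yl]oxy}-5-methoxypyridazine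
Product: 18 (2R,3S)-3-(benzyloxy)-2-[4-(benzyloxy)-3,5-dimethoxyphenyl]-5-{2-[3-(benzyloxy)phenyl]ethyl}-7-methoxychromane, via diazabicyclooctatriene cycloadduct 17 (not isolated)
Conditions: 1,3,5-triisopropylbenzene, 230 °C, sealed tube, Ar
Reagents that add atoms: none
Why: Intramolecular inverse-electron-demand Diels–Alder reaction of the 1,2-diazine (C3 and C6 as diene termini) with the tethered alkyne, then retro-Diels–Alder loss of N2, builds benzene ring A and pyran ring C in one operation with fixed regiochemistry (OMe at C7, arylethyl chain at C5); this is a known reaction type for alkyne-tethered pyridazines, and since no bond to C2 or C3 is broken the (2R,3S) configuration is carried through.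

Step 9
Reactants: 18 (2R,3S)-3-(benzyloxy)-2-[4-(benzyloxy)-3,5-dimethoxyphenyl]-5-{2-[3-(benzyloxy)phenyl]ethyl}-7-methoxychromane
Product: 19 (2R,3S)-2-(4-hydroxy-3,5-dimethoxyphenyl)-5-[2-(3-hydroxyphenyl)ethyl]-7-methoxychroman-3-ol
Conditions: H2 (1 atm), Pd(OH)2/C, THF–MeOH, rt
Reagents that add atoms: none
Why: Catalytic hydrogenolysis removes the two aryl benzyl ethers and the C3 benzyl ether, while the cyclic C2–O bond of flavan-3-ols survives these conditions, so both stereocentres are unchanged.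

**Compound list**

1 | 4-(benzyloxy)-3,5-dimethoxybenzaldehyde | O=Cc1cc(OC)c(OCc2ccccc2)c(OC)c1 | starting material
2 | vinylmagnesium bromide | C=C[Mg]Br | starting material
3 | rac-1-[4-(benzyloxy)-3,5-dimethoxyphenyl]prop-2-en-1-ol | C=CC(O)c1cc(OC)c(OCc2ccccc2)c(OC)c1 | intermediate
4 | (R)-[4-(benzyloxy)-3,5-dimethoxyphenyl][(2S)-oxiran-2-yl]methanol | O[C@H](c1cc(OC)c(OCc2ccccc2)c(OC)c1)[C@@H]1CO1 | intermediate
5 | (2S)-2-{(R)-[4-(benzyloxy)-3,5-dimethoxyphenyl][(4-methoxybenzyl)oxy]methyl}oxirane | COc1ccc(CO[C@H](c2cc(OC)c(OCc3ccccc3)c(OC)c2)[C@@H]2CO2)cc1 | intermediate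
6 | 3-(benzyloxy)benzyl bromide | BrCc1cccc(OCc2ccccc2)c1 | starting material
7 | 1-(trimethylsilyl)propyne | CC#C[Si](C)(C)C | starting material
8 | [3-(trimethylsilyl)prop-2-yn-1-yl]lithium | [Li]CC#C[Si](C)(C)C | intermediate
9 | {4-[3-(benzyloxy)phenyl]but-1-yn-1-yl}trimethylsilane | C[Si](C)(C)C#CCCc1cccc(OCc2ccccc2)c1 | intermediate
10 | 1-(benzyloxy)-3-(but-3-yn-1-yl)benzene | C#CCCc1cccc(OCc2ccccc2)c1 | intermediate
11 | {4-[3-(benzyloxy)phenyl]but-1-yn-1-yl}lithium | [Li]C#CCCc1cccc(OCc2ccccc2)c1 | intermediate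
12 | lithium (1R,2S)-1-[4-(benzyloxy)-3,5-dimethoxyphenyl]-7-[3-(benzyloxy)phenyl]-1-[(4-methoxybenzyl)oxy]hept-4-yn-2-olate | COc1ccc(CO[C@H](c2cc(OC)c(OCc3ccccc3)c(OC)c2)[C@@H]([O-])CC#CCCc2cccc(OCc3ccccc3)c2)cc1.[Li+] | intermediate
13 | (1R,2S)-2-(benzyloxy)-1-[4-(benzyloxy)-3,5-dimethoxyphenyl]-7-[3-(benzyloxy)phenyl]hept-4-yn-1-yl 4-methoxybenzyl ether | COc1ccc(CO[C@H](c2cc(OC)c(OCc3ccccc3)c(OC)c2)[C@@H](OCc2ccccc2)CC#CCCc2cccc(OCc3ccccc3)c2)cc1 | intermediate
14 | (1R,2S)-2-(benzyloxy)-1-[4-(benzyloxy)-3,5-dimethoxyphenyl]-7-[3-(benzyloxy)phenyl]hept-4-yn-1-ol | O[C@H](c1cc(OC)c(OCc2ccccc2)c(OC)c1)[C@@H](OCc1ccccc1)CC#CCCc1cccc(OCc2ccccc2)c1 | intermediate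
15 | 3-chloro-5-methoxypyridazine | COc1cnnc(Cl)c1 | starting material
16 | 3-{[(1R,2S)-2-(benzyloxy)-1-[4-(benzyloxy)-3,5-dimethoxyphenyl]-7-[3-(benzyloxy)phenyl]hept-4-yn-1-yl]oxy}-5-methoxypyridazine | COc1cnnc(O[C@H](c2cc(OC)c(OCc3ccccc3)c(OC)c2)[C@@H](OCc2ccccc2)CC#CCCc2cccc(OCc3ccccc3)c2)c1 | intermediate
17 | 2,3-diazabicyclo[2.2.2]octa-2,5,7-triene cycloadduct of 16 (pyran ring already closed; bridgehead configuration unassigned, both forms give 18) | COC1=CC23O[C@H](c4cc(OC)c(OCc5ccccc5)c(OC)c4)[C@@H](OCc4ccccc4)CC2=C(CCc2cccc(OCc4ccccc4)c2)C1N=N3 | intermediate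
18 | (2R,3S)-3-(benzyloxy)-2-[4-(benzyloxy)-3,5-dimethoxyphenyl]-5-{2-[3-(benzyloxy)phenyl]ethyl}-7-methoxychromane | COc1cc(CCc2cccc(OCc3ccccc3)c2)c2c(c1)O[C@H](c1cc(OC)c(OCc3ccccc3)c(OC)c1)[C@@H](OCc1ccccc1)C2 | intermediate
19 | (2R,3S)-2-(4-hydroxy-3,5-dimethoxyphenyl)-5-[2-(3-hydroxyphenyl)ethyl]-7-methoxychroman-3-ol (CNP0118545.1) | COc1cc(CCc2cccc(O)c2)c2c(c1)O[C@H](c1cc(OC)c(O)c(OC)c1)[C@@H](O)C2 | target

**Totals**
Total step count: 9. Longest linear sequence: 8 (steps 1, 2, 3, 5, 6, 7, 8, 9).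

**Three steps most likely to fail**

Step 8 (cycloaddition). The diazine carries two donor alkoxy groups, the alkyne is unactivated and the tether closes a six-membered ring, so the substrate is at the edge of the known scope. The benzylic heteroaryl ether may also eliminate at 230 °C. The fallback sets out from 16 and changes the dienophile. Semi-hydrogenation (H2, Pd/CaCO3 poisoned with Pb(OAc)2, quinoline) gives the (4Z)-alkenyl pyridazinyl ether F1. An alkene is a better inverse-demand dienophile than the alkyne, so cycloaddition and N2 loss can run at about 160–180 °C and give the 4a,5-dihydrochromene F2. Dehydrogenation with DDQ aromatises ring A, and the route is rejoined at 18.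

Step 7 (SNAr). The chloride is deactivated by the 5-methoxy group and the alkoxide is secondary and hindered, so heating may cause elimination of the product ether before conversion is complete. The fallback sets out from 14 and 15 and replaces the addition–elimination by a palladium-catalysed C–O cross-coupling ([Pd(C3H5)Cl]2, RockPhos, Cs2CO3, toluene, 90 °C). This needs only a weak base and returns directly at 16; new compounds: none F0.

Step 6 (PMB removal). DDQ may also oxidise the benzylic C–H of the electron-rich trialkoxyaryl carbinol ether. The fallback sets out from 4 and changes the protecting-group plan. Silylation (TBSCl, imidazole, DMF) gives the silyl-protected epoxide F3. Addition of 11 mediated by BF3·OEt2 at −78 °C opens the epoxide without a free alkoxide, so the silyl group cannot migrate, and gives the silyl-protected alkynol F4. Neutral benzylation with 2-benzyloxy-1-methylpyridinium triflate and MgO gives the silyl benzyl diether F5. Bu4NF then removes the silyl group, and the route is rejoined at 14.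

Further compounds
F1 | step 8 | 3-{[(1R,2S,4Z)-2-(benzyloxy)-1-[4-(benzyloxy)-3,5-dimethoxyphenyl]-7-[3-(benzyloxy)phenyl]hept-4-en-1-yl]oxy}-5-methoxypyridazine | COc1cnnc(O[C@H](c2cc(OC)c(OCc3ccccc3)c(OC)c2)[C@@H](OCc2ccccc2)C/C=C\CCc2cccc(OCc3ccccc3)c2)c1
F2 | step 8 | (2R,3S)-3-(benzyloxy)-2-[4-(benzyloxy)-3,5-dimethoxyphenyl]-5-{2-[3-(benzyloxy)phenyl]ethyl}-7-methoxy-3,4,4a,5-tetrahydro-2H-chromene (C4a and C5 unassigned) | COC1=CC(CCc2cccc(OCc3ccccc3)c2)C2C[C@H](OCc3ccccc3)[C@@H](c3cc(OC)c(OCc4ccccc4)c(OC)c3)OC2=C1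
F0 | step 7 | none | none
F3 | step 6 | {(R)-[4-(benzyloxy)-3,5-dimethoxyphenyl][(2S)-oxiran-2-yl]methoxy}(tert-butyl)dimethylsilane | CC(C)(C)[Si](C)(C)O[C@H](c1cc(OC)c(OCc2ccccc2)c(OC)c1)[C@@H]1CO1
F4 | step 6 | (1R,2S)-1-[4-(benzyloxy)-3,5-dimethoxyphenyl]-7-[3-(benzyloxy)phenyl]-1-[(tert-butyldimethylsilyl)oxy]hept-4-yn-2-ol | CC(C)(C)[Si](C)(C)O[C@H](c1cc(OC)c(OCc2ccccc2)c(OC)c1)[C@@H](O)CC#CCCc1cccc(OCc2ccccc2)c1
F5 | step 6 | {[(1R,2S)-2-(benzyloxy)-1-[4-(benzyloxy)-3,5-dimethoxyphenyl]-7-[3-(benzyloxy)phenyl]hept-4-yn-1-yl]oxy}(tert-butyl)dimethylsilane | CC(C)(C)[Si](C)(C)O[C@H](c1cc(OC)c(OCc2ccccc2)c(OC)c1)[C@@H](OCc1ccccc1)CC#CCCc1cccc(OCc2ccccc2)c1
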